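## Retrosynthetic overview

1. The target ← its 2-(trimethylsilyl)ethyl ester ← the 13-membered ring is opened at the acyl–tetronate bond: Pd-catalysed carbonylative C-acylation of a spirotetronic acid by a (Z)-alkenyl iodide (macrocycle formed last).
2. Seco iodide ← Stork–Zhao olefination of an aldehyde ← sp3–sp3 Negishi coupling of fragment A (spirotetronate alkylzinc) with fragment B (syn-dimethyl alkyl iodide).
3. Fragment A: tetronate ring by Dieckmann closure onto a cis-fused γ-lactone ← Pd alkoxycarbonylation of a bromocyclohexene ← enolate hydroxylation ← BINOL/Zn/Mg-templated Diels–Alder of a 4-bromodienol with methyl acrylate (cyclohexene formed first).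
4. Fragment B: two iterative Cu/Josiphos conjugate additions of MeMgBr to enethioates grown from glycolaldehyde.
5. Ring order: cyclohexene (with a temporary γ-lactone) → spiro-fused tetronate → 13-membered carbocycle.

Assumption: the ligand-controlled steps 4, 12 and 15 show the facial selectivity reported for the parent substrates of these methods; if a step gives the mirror-image sense, the other enantiomer of the ligand is used.

## Fragment A

Step 1
Reactants: 1 crotonaldehyde
Product: 3 (Z)-2-bromobut-2-enal, via 2,3-dibromobutanal 2 (not isolated)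
Conditions: Br2, CH2Cl2, −20 °C; then Et3N, 0 °C to rt
Reagents that add atoms: bromine, BrBr
Why: Bromination–dehydrobromination (anti addition, then loss of HBr from the acidic α-position) gives the α-bromoenal as the more stable Z isomer, methyl trans to CHO.

Step 2
Reactants: 3 (Z)-2-bromobut-2-enal
Product: 4 ethyl (2E,4Z)-4-bromohexa-2,4-dienoate
Conditions: (EtO)2P(O)CH2CO2Et, NaH, THF, 0 °C to rt
Reagents that add atoms: triethyl phosphonoacetate, CCOC(=O)CP(=O)(OCC)OCC
Why: Horner–Wadsworth–Emmons olefination with a stabilised phosphonate gives the new alkene E and leaves the bromoalkene geometry untouched.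

Step 3
Reactants: 4 ethyl (2E,4Z)-4-bromohexa-2,4-dienoate
Product: 5 (2E,4Z)-4-bromohexa-2,4-dien-1-ol
Conditions: i-Bu2AlH (2.3 equiv), CH2Cl2, −78 °C; aq. potassium sodium tartrate
Reagents that add atoms: none
Why: Clean 1,2-reduction of the dienoate by the aluminium hydride at low temperature gives the dienol without touching the vinyl bromide.

Step 4
Reactants: 5 (2E,4Z)-4-bromohexa-2,4-dien-1-ol; 6 methyl acrylate
Product: 8 (3aR,6S,7aR)-5-bromo-6-methyl-3a,6,7,7a-tetrahydro-2-benzofuran-1(3H)-one, via hydroxy ester 7 (not isolated)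
Conditions: Me2Zn (1.1 equiv), (R)-BINOL (0.2 equiv), MeMgBr (1.0 equiv), 6 (3 equiv), CH2Cl2, 0 °C to rt; 1 M HCl
Reagents that add atoms: none
Why: Lewis-acid-templated Diels–Alder reaction (Ward type): the Zn/Mg BINOLate holds the dienol alkoxide and the acrylate carbonyl together, so the acrylate α-carbon bonds to the carbinol-bearing diene terminus through an endo transition state (ester, CH2O arm and methyl all cis), BINOL selects the diene face and thereby sets the three ring stereocentres, and the cis hydroxy ester lactonises.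

Step 5
Reactants: 8 the cis-fused bromolactone
Product: 10 (3aR,6S,7aS)-5-bromo-7a-hydroxy-6-methyl-3a,6,7,7a-tetrahydro-2-benzofuran-1(3H)-one, via potassium enolate 9 (not isolated)
Conditions: KN(SiMe3)2, THF, −78 °C; then 2-(phenylsulfonyl)-3-phenyloxaziridine, −78 °C; aq. NH4Cl
Reagents that add atoms: 2-(phenylsulfonyl)-3-phenyloxaziridine, O=S(=O)(N1OC1c1ccccc1)c1ccccc1
Why: Davis enolate hydroxylation; the ring-fusion enolate can only be attacked on the face that keeps the cis ring fusion, so oxygen takes the place of the former α-hydrogen (trans to the CH2O arm and the methyl group) and fixes the future spiro centre.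

Step 6
Reactants: 10 the α-hydroxy lactone
Product: 11 (3aR,6S,7aS)-5-bromo-6-methyl-1-oxo-1,3,3a,6-tetrahydro-2-benzofuran-7a(7H)-yl acetate
Conditions: Ac2O, DMAP, Et3N, CH2Cl2, 40 °C
Reagents that add atoms: acetic anhydride, CC(=O)OC(C)=O
Why: DMAP-catalysed acylation (Steglich type) of the tertiary alcohol installs the two-carbon unit needed for the tetronate.

Step 7
Reactants: 11 the bromo acetate
Product: 12 2-(trimethylsilyl)ethyl (3aR,6S,7aS)-7a-acetoxy-6-methyl-1-oxo-1,3,3a,6,7,7a-hexahydro-2-benzofuran-5-carboxylate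
Conditions: Pd(OAc)2 (5 mol %), Xantphos (6 mol %), CO (1 atm), Me3SiCH2CH2OH (5 equiv), Et3N, DMF, 70 °C
Reagents that add atoms: carbon monoxide, [C-]#[O+]; 2-(trimethylsilyl)ethanol, C[Si](C)(C)CCO
Why: Palladium-catalysed alkoxycarbonylation (Heck carbonylation) of the cyclohexenyl bromide: oxidative addition to zerovalent palladium, CO insertion and alcoholysis give the enoate after all strongly basic enolate chemistry on the ring is finished.

Step 8
Reactants: 12 the acetoxy lactone ester
Product: 14 2-(trimethylsilyl)ethyl (5S,6R,9S)-6-(hydroxymethyl)-4-methoxy-9-methyl-2-oxo-1-oxaspiro[4.5]deca-3,7-diene-8-carboxylate, via lithium tetronate 13 (not isolated)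
Conditions: LiN(SiMe3)2 (1.15 equiv), THF, −78 to −20 °C; then Me2SO4, DMPU, 0 °C to rt
Reagents that add atoms: dimethyl sulfate, COS(=O)(=O)OC
Why: Dieckmann cyclisation of the acetate enolate onto the γ-lactone carbonyl builds the spirotetronate and releases the CH2OH arm (the expelled alkoxide deprotonates the tetronic acid, so about one equivalent of base suffices), and the tetronate anion is O-methylated in the same flask.

Step 9
Reactants: 14 the hydroxymethyl methyl tetronate
Product: 15 2-(trimethylsilyl)ethyl (5S,6S,9S)-6-(iodomethyl)-4-methoxy-9-methyl-2-oxo-1-oxaspiro[4.5]deca-3,7-diene-8-carboxylate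
Conditions: PPh3, imidazole, I2, toluene/MeCN, rt to 50 °C
Reagents that add atoms: iodine, II
Why: Appel-type (Garegg–Samuelsson) iodination converts the primary alcohol into the iodide under neutral conditions without touching the ring stereocentres.

## Fragment B

Step 10
Reactants: 16 glycolaldehyde dimer (1,4-dioxane-2,5-diol)
Product: 17 S-ethyl (2E)-4-hydroxybut-2-enethioate
Conditions: Ph3P=CHC(O)SEt (2.1 equiv), CH2Cl2, reflux
Reagents that add atoms: S-ethyl 2-(triphenylphosphoranylidene)ethanethioate, CCSC(=O)C=P(c1ccccc1)(c1ccccc1)c1ccccc1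
Why: Wittig olefination of the masked hydroxy aldehyde with a stabilised ylide gives the E enethioate directly.

Step 11
Reactants: 17 S-ethyl (2E)-4-hydroxybut-2-enethioate
Product: 18 S-ethyl (2E)-4-[(triethylsilyl)oxy]but-2-enethioate
Conditions: Et3SiCl, imidazole, CH2Cl2, 0 °C
Reagents that add atoms: chlorotriethylsilane, CC[Si](Cl)(CC)CC
Why: Standard silyl ether formation protects the primary alcohol with a group that can later be oxidised off in one operation.

Step 12
Reactants: 18 the silyloxy enethioate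
Product: 19 S-ethyl (3R)-3-methyl-4-[(triethylsilyl)oxy]butanethioate
Conditions: MeMgBr (1.2 equiv), CuBr·SMe2 (2 mol %), (S)-1-[(R)-2-(diphenylphosphino)ferrocenyl]ethyldicyclohexylphosphine (2.4 mol %), t-BuOMe, −75 °C
Reagents that add atoms: methylmagnesium bromide, C[Mg]Br
Why: Copper-catalysed asymmetric conjugate addition of a Grignard reagent to an α,β-unsaturated thioester (Feringa–Minnaard); the chiral ferrocenyl diphosphine delivers methyl to one enantiotopic face and sets the first methyl stereocentre.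

Step 13
Reactants: 19 the β-methyl thioester
Product: 20 (3R)-3-methyl-4-[(triethylsilyl)oxy]butanal
Conditions: i-Bu2AlH (1.1 equiv), CH2Cl2, −65 °C
Reagents that add atoms: none
Why: Partial reduction of the thioester stops at the aldehyde because the tetrahedral aluminium hemithioacetal is stable at low temperature.

Step 14
Reactants: 20 the β-methyl aldehyde
Product: 21 S-ethyl (2E,5R)-5-methyl-6-[(triethylsilyl)oxy]hex-2-enethioate
Conditions: Ph3P=CHC(O)SEt, CH2Cl2, reflux
Reagents that add atoms: S-ethyl 2-(triphenylphosphoranylidene)ethanethioate, CCSC(=O)C=P(c1ccccc1)(c1ccccc1)c1ccccc1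
Why: Wittig homologation with the stabilised ylide gives the E enethioate for the second iteration; the stereocentre is β to the aldehyde and cannot epimerise.

Step 15
Reactants: 21 the homologated enethioate
Product: 22 S-ethyl (3S,5R)-3,5-dimethyl-6-[(triethylsilyl)oxy]hexanethioate
Conditions: MeMgBr (1.2 equiv), CuBr·SMe2 (2 mol %), (S)-1-[(R)-2-(diphenylphosphino)ferrocenyl]ethyldicyclohexylphosphine (2.4 mol %), t-BuOMe, −75 °C
Reagents that add atoms: methylmagnesium bromide, C[Mg]Br
Why: Second catalyst-controlled asymmetric conjugate addition; the same ligand enantiomer overrides the remote stereocentre and gives the syn-1,3-dimethyl array.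

Step 16
Reactants: 22 the syn-dimethyl thioester
Product: 23 (3S,5R)-3,5-dimethyl-6-[(triethylsilyl)oxy]hexan-1-ol
Conditions: LiAlH4, THF, −20 to 0 °C
Reagents that add atoms: none
Why: Hydride reduction of the thioester to the primary alcohol leaves the silyl ether and both stereocentres untouched.

Step 17
Reactants: 23 the chain alcohol
Product: 24 triethyl{[(2R,4S)-6-iodo-2,4-dimethylhexyl]oxy}silane
Conditions: PPh3, imidazole, I2, CH2Cl2, 0 °C
Reagents that add atoms: iodine, II
Why: Appel-type iodination under imidazole buffering gives the unhindered primary iodide and spares the silyl ether.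

## Union and endgame

Step 18
Reactants: 15 the spirotetronate iodide; 24 the chain iodide
Product: 26 2-(trimethylsilyl)ethyl (5S,6S,9S)-6-{(4R,6R)-4,6-dimethyl-7-[(triethylsilyl)oxy]heptyl}-4-methoxy-9-methyl-2-oxo-1-oxaspiro[4.5]deca-3,7-diene-8-carboxylate, via alkylzinc iodide 25 (not isolated)
Conditions: 15 (1.25 equiv), Zn dust (BrCH2CH2Br/Me3SiCl-activated), LiCl, THF, 40 °C; then 24 (1.0 equiv), PdCl2(IPr)(3-chloropyridine) (4 mol %), THF/DMI, rt
Reagents that add atoms: none
Why: Knochel zinc insertion followed by an alkyl–alkyl Negishi cross-coupling; the hindered partner is the nucleophile, the unhindered primary iodide undergoes oxidative addition, and the bulky carbene ligand suppresses β-hydride elimination.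

Step 19
Reactants: 26 the coupled silyl ether
Product: 27 2-(trimethylsilyl)ethyl (5S,6S,9S)-6-[(4R,6R)-4,6-dimethyl-7-oxoheptyl]-4-methoxy-9-methyl-2-oxo-1-oxaspiro[4.5]deca-3,7-diene-8-carboxylate
Conditions: (COCl)2, DMSO, CH2Cl2, −78 to −40 °C; then Et3N, −78 to 0 °C
Reagents that add atoms: none
Why: Swern conditions cleave and oxidise a primary triethylsilyl ether in one pot, giving the α-methyl aldehyde without acid or base strong enough to epimerise it.

Step 20
Reactants: 27 the α-methyl aldehyde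
Product: 28 2-(trimethylsilyl)ethyl (5S,6S,9S)-6-[(4R,6R,7Z)-8-iodo-4,6-dimethylnon-7-en-1-yl]-4-methoxy-9-methyl-2-oxo-1-oxaspiro[4.5]deca-3,7-diene-8-carboxylate
Conditions: Ph3P(Et)I, n-BuLi, THF, rt; I2, −78 °C; NaN(SiMe3)2, −20 °C; then 27, −78 to −20 °C
Reagents that add atoms: ethyltriphenylphosphonium iodide, CC[P+](c1ccccc1)(c1ccccc1)c1ccccc1.[I-]; iodine, II
Why: Stork–Zhao olefination with the α-iodo ylide is kinetically Z-selective and places iodine cis to the chain, which is the geometry the enone of the target needs.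

Step 21
Reactants: 28 the (Z)-alkenyl iodide
Product: 29 2-(trimethylsilyl)ethyl (5S,6S,9S)-4-hydroxy-6-[(4R,6R,7Z)-8-iodo-4,6-dimethylnon-7-en-1-yl]-9-methyl-2-oxo-1-oxaspiro[4.5]deca-3,7-diene-8-carboxylate
Conditions: LiCl (10 equiv), DMSO, 55 °C; 0.5 M HCl
Reagents that add atoms: none
Why: SN2 demethylation of the vinylogous methyl ester by chloride (Krapcho-type) frees the tetronic acid while the silylethyl ester and the alkenyl iodide stay intact.

Step 22
Reactants: 29 the seco iodo tetronic acid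
Product: 31 2-(trimethylsilyl)ethyl ester of the target, via chloromagnesium tetronate 30 (not isolated)
Conditions: Pd2(dba)3 (5 mol %), Xantphos (12 mol %), CO (1 atm), MgCl2 (2 equiv), Et3N (4 equiv), MeCN/THF, 60 °C, 29 added over 12 h to 2 mM; 0.5 M HCl
Reagents that add atoms: carbon monoxide, [C-]#[O+]
Why: Proposed new method: intramolecular palladium-catalysed carbonylative C-acylation of a tetronic acid by an alkenyl iodide, in which oxidative addition to zerovalent palladium and CO insertion (both with retention) give the (Z)-acyl palladium iodide, the chelated magnesium tetronate attacks through its soft C3 carbon, and the wide-bite-angle diphosphine forces C–C reductive elimination to close the 13-membered ring as the 3-acyl tetronic acid; the closest known reaction type is the Pd-catalysed carbonylative α-arylation of magnesium enolates of 1,3-dicarbonyl compounds with aryl halides, together with carbonylative macrolactonisation of alkenyl iodides.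

Step 23
Reactants: 31 2-(trimethylsilyl)ethyl ester of the target
Product: 32 target
Conditions: Bu4NF, THF, 0 °C to rt; aq. KHSO4
Reagents that add atoms: none
Why: Fluoride-induced β-elimination of the 2-(trimethylsilyl)ethyl ester releases the carboxylic acid without acid, which could trigger oxa-Michael closure, or hydroxide, which could attack the lactone.

## Compound list

1 | crotonaldehyde, (E)-but-2-enal | C/C=C/C=O | starting material
2 | 2,3-dibromobutanal (racemic) | CC(Br)C(Br)C=O | intermediate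
3 | (Z)-2-bromobut-2-enal | C/C=C(Br)/C=O | intermediate
4 | ethyl (2E,4Z)-4-bromohexa-2,4-dienoate | C/C=C(Br)/C=C/C(=O)OCC | intermediate
5 | (2E,4Z)-4-bromohexa-2,4-dien-1-ol | C/C=C(Br)/C=C/CO | intermediate
6 | methyl acrylate | C=CC(=O)OC | starting material
7 | methyl (1R,2R,5S)-4-bromo-2-(hydroxymethyl)-5-methylcyclohex-3-ene-1-carboxylate | OC[C@H]1C=C(Br)[C@@H](C)C[C@H]1C(=O)OC | intermediate
8 | (3aR,6S,7aR)-5-bromo-6-methyl-3a,6,7,7a-tetrahydro-2-benzofuran-1(3H)-one (cis-fused, methyl cis to the CH2O arm) | O=C1OC[C@H]2C=C(Br)[C@@H](C)C[C@@H]12 | intermediate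
9 | potassium (3aS,6S)-5-bromo-6-methyl-3,3a,6,7-tetrahydro-2-benzofuran-1-olate (enolate of 8) | [K+].[O-]C1=C2C[C@H](C)C(Br)=C[C@@H]2CO1 | intermediate
10 | (3aR,6S,7aS)-5-bromo-7a-hydroxy-6-methyl-3a,6,7,7a-tetrahydro-2-benzofuran-1(3H)-one | O=C1OC[C@H]2C=C(Br)[C@@H](C)C[C@@]12O | intermediate
11 | (3aR,6S,7aS)-5-bromo-6-methyl-1-oxo-1,3,3a,6-tetrahydro-2-benzofuran-7a(7H)-yl acetate | O=C1OC[C@H]2C=C(Br)[C@@H](C)C[C@@]12OC(C)=O | intermediate
12 | 2-(trimethylsilyl)ethyl (3aR,6S,7aS)-7a-acetoxy-6-methyl-1-oxo-1,3,3a,6,7,7a-hexahydro-2-benzofuran-5-carboxylate | O=C1OC[C@H]2C=C(C(=O)OCC[Si](C)(C)C)[C@@H](C)C[C@@]12OC(C)=O | intermediate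
13 | lithium (5S,6R,9S)-6-(hydroxymethyl)-9-methyl-2-oxo-8-{[2-(trimethylsilyl)ethoxy]carbonyl}-1-oxaspiro[4.5]deca-3,7-dien-4-olate | [Li+].OC[C@H]1C=C(C(=O)OCC[Si](C)(C)C)[C@@H](C)C[C@]12OC(=O)C=C2[O-] | intermediate
14 | 2-(trimethylsilyl)ethyl (5S,6R,9S)-6-(hydroxymethyl)-4-methoxy-9-methyl-2-oxo-1-oxaspiro[4.5]deca-3,7-diene-8-carboxylate | OC[C@H]1C=C(C(=O)OCC[Si](C)(C)C)[C@@H](C)C[C@]12OC(=O)C=C2OC | intermediate
15 | 2-(trimethylsilyl)ethyl (5S,6S,9S)-6-(iodomethyl)-4-methoxy-9-methyl-2-oxo-1-oxaspiro[4.5]deca-3,7-diene-8-carboxylate | IC[C@H]1C=C(C(=O)OCC[Si](C)(C)C)[C@@H](C)C[C@]12OC(=O)C=C2OC | intermediate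
16 | glycolaldehyde dimer, 1,4-dioxane-2,5-diol | OC1COC(O)CO1 | starting material
17 | S-ethyl (2E)-4-hydroxybut-2-enethioate | CCSC(=O)/C=C/CO | intermediate
18 | S-ethyl (2E)-4-[(triethylsilyl)oxy]but-2-enethioate | CCSC(=O)/C=C/CO[Si](CC)(CC)CC | intermediate
19 | S-ethyl (3R)-3-methyl-4-[(triethylsilyl)oxy]butanethioate | CC[Si](CC)(CC)OC[C@H](C)CC(=O)SCC | intermediate
20 | (3R)-3-methyl-4-[(triethylsilyl)oxy]butanal | CC[Si](CC)(CC)OC[C@H](C)CC=O | intermediate
21 | S-ethyl (2E,5R)-5-methyl-6-[(triethylsilyl)oxy]hex-2-enethioate | CC[Si](CC)(CC)OC[C@H](C)C/C=C/C(=O)SCC | intermediate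
22 | S-ethyl (3S,5R)-3,5-dimethyl-6-[(triethylsilyl)oxy]hexanethioate (syn-dimethyl) | CC[Si](CC)(CC)OC[C@H](C)C[C@H](C)CC(=O)SCC | intermediate
23 | (3S,5R)-3,5-dimethyl-6-[(triethylsilyl)oxy]hexan-1-ol | CC[Si](CC)(CC)OC[C@H](C)C[C@H](C)CCO | intermediate
24 | triethyl{[(2R,4S)-6-iodo-2,4-dimethylhexyl]oxy}silane | CC[Si](CC)(CC)OC[C@H](C)C[C@H](C)CCI | intermediate
25 | iodo{[(5S,6S,9S)-4-methoxy-9-methyl-2-oxo-8-{[2-(trimethylsilyl)ethoxy]carbonyl}-1-oxaspiro[4.5]deca-3,7-dien-6-yl]methyl}zinc | I[Zn]C[C@H]1C=C(C(=O)OCC[Si](C)(C)C)[C@@H](C)C[C@]12OC(=O)C=C2OC | intermediate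
26 | 2-(trimethylsilyl)ethyl (5S,6S,9S)-6-{(4R,6R)-4,6-dimethyl-7-[(triethylsilyl)oxy]heptyl}-4-methoxy-9-methyl-2-oxo-1-oxaspiro[4.5]deca-3,7-diene-8-carboxylate | CC[Si](CC)(CC)OC[C@H](C)C[C@H](C)CCC[C@H]1C=C(C(=O)OCC[Si](C)(C)C)[C@@H](C)C[C@]12OC(=O)C=C2OC | intermediate
27 | 2-(trimethylsilyl)ethyl (5S,6S,9S)-6-[(4R,6R)-4,6-dimethyl-7-oxoheptyl]-4-methoxy-9-methyl-2-oxo-1-oxaspiro[4.5]deca-3,7-diene-8-carboxylate | O=C[C@H](C)C[C@H](C)CCC[C@H]1C=C(C(=O)OCC[Si](C)(C)C)[C@@H](C)C[C@]12OC(=O)C=C2OC | intermediate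
28 | 2-(trimethylsilyl)ethyl (5S,6S,9S)-6-[(4R,6R,7Z)-8-iodo-4,6-dimethylnon-7-en-1-yl]-4-methoxy-9-methyl-2-oxo-1-oxaspiro[4.5]deca-3,7-diene-8-carboxylate | C/C(I)=C/[C@H](C)C[C@H](C)CCC[C@H]1C=C(C(=O)OCC[Si](C)(C)C)[C@@H](C)C[C@]12OC(=O)C=C2OC | intermediate
29 | 2-(trimethylsilyl)ethyl (5S,6S,9S)-4-hydroxy-6-[(4R,6R,7Z)-8-iodo-4,6-dimethylnon-7-en-1-yl]-9-methyl-2-oxo-1-oxaspiro[4.5]deca-3,7-diene-8-carboxylate | C/C(I)=C/[C@H](C)C[C@H](C)CCC[C@H]1C=C(C(=O)OCC[Si](C)(C)C)[C@@H](C)C[C@]12OC(=O)C=C2O | intermediate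
30 | chloromagnesium salt (4-olate) of 29 | C/C(I)=C/[C@H](C)C[C@H](C)CCC[C@H]1C=C(C(=O)OCC[Si](C)(C)C)[C@@H](C)C[C@]12OC(=O)C=C2O[Mg]Cl | intermediate
31 | 2-(trimethylsilyl)ethyl ester of the target | CC1=C/[C@H](C)C[C@H](C)CCC[C@H]2C=C(C(=O)OCC[Si](C)(C)C)[C@@H](C)C[C@]23OC(=O)\C(=C\1O)C3=O | intermediate
32 | target | CC1=C/[C@H](C)C[C@H](C)CCC[C@H]2C=C(C(=O)O)[C@@H](C)C[C@]23OC(=O)\C(=C\1O)C3=O | target

## Step count and risk

Total step count: 23.
Longest linear sequence: 15 steps (steps 1–9, 18, 19–23). The other branch is 14 steps (steps 10–17, 18–23).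

The three steps most likely to fail:

Step 4 (templated asymmetric Diels–Alder on a 4-bromodienol; regio-, endo- and face control all rest on the template). The fallback sets out from 5 and comes back at 8. Compound 5 is silylated (t-BuMe2SiCl, imidazole) to the tert-butyldimethylsilyl ether of the dienol F1. F1 then undergoes an untethered, endo-selective Diels–Alder reaction with 2,2,2-trifluoroethyl acrylate under a triflimide-activated o-tolyl oxazaborolidine (Corey type), with regiochemistry set by the para-directing ring bromine, to give the cyclohexene trifluoroethyl ester F2. Bu4NF removes the silyl group and the freed alcohol closes onto the cis ester with loss of trifluoroethanol, which gives 8.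

Step 18 (alkyl–alkyl Negishi coupling with a β-branched, densely functionalised zinc reagent). The fallback sets out from 14 and 23 and comes back at 26. Compound 14 is converted by Mitsunobu reaction with 1-phenyl-1H-tetrazole-5-thiol into the tetrazolyl sulfide F3 and oxidised ((NH4)6Mo7O24, H2O2) to the tetrazolyl sulfone F4. Compound 23 is oxidised with Dess–Martin periodinane to the chain aldehyde F5. Julia–Kocienski olefination (KN(SiMe3)2, DME, −60 °C, base added to the mixture of F4 and F5) joins them as the disubstituted alkene F6, whose E/Z ratio is irrelevant. Diimide (2-nitrobenzenesulfonyl hydrazide, Et3N) then saturates only this unconjugated alkene and gives 26.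

Step 22 (the proposed carbonylative macrocyclisation; O- versus C-acylation, oligomerisation and Z/E drift of the enoyl unit are the risks). The fallback uses known chemistry, sets out from 28 and comes back at 31. Compound 28 is hydroxycarbonylated with retention (Pd(OAc)2, Xantphos, CO, H2O, Et3N, DMF) to the (Z)-2-methylenoic acid F7. LiCl in DMSO then frees the tetronic acid and gives the seco acid F8. DCC and DMAP under high dilution effect O-acylation followed by the DMAP-mediated O-to-C acyl shift (the established 3-acylation of tetronic acids) and give 31.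

## Further compounds

F1 | step 4 | tert-butyl{[(2E,4Z)-4-bromohexa-2,4-dien-1-yl]oxy}dimethylsilane | C/C=C(Br)/C=C/CO[Si](C)(C)C(C)(C)C
F2 | step 4 | 2,2,2-trifluoroethyl (1R,2R,5S)-4-bromo-2-{[(tert-butyldimethylsilyl)oxy]methyl}-5-methylcyclohex-3-ene-1-carboxylate | CC(C)(C)[Si](C)(C)OC[C@H]1C=C(Br)[C@@H](C)C[C@H]1C(=O)OCC(F)(F)F
F3 | step 18 | 2-(trimethylsilyl)ethyl (5S,6S,9S)-4-methoxy-9-methyl-2-oxo-6-{[(1-phenyl-1H-tetrazol-5-yl)sulfanyl]methyl}-1-oxaspiro[4.5]deca-3,7-diene-8-carboxylate | S(C[C@H]1C=C(C(=O)OCC[Si](C)(C)C)[C@@H](C)C[C@]12OC(=O)C=C2OC)c1nnnn1-c1ccccc1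
F4 | step 18 | 2-(trimethylsilyl)ethyl (5S,6S,9S)-4-methoxy-9-methyl-2-oxo-6-{[(1-phenyl-1H-tetrazol-5-yl)sulfonyl]methyl}-1-oxaspiro[4.5]deca-3,7-diene-8-carboxylate | O=S(=O)(C[C@H]1C=C(C(=O)OCC[Si](C)(C)C)[C@@H](C)C[C@]12OC(=O)C=C2OC)c1nnnn1-c1ccccc1
F5 | step 18 | (3S,5R)-3,5-dimethyl-6-[(triethylsilyl)oxy]hexanal | CC[Si](CC)(CC)OC[C@H](C)C[C@H](C)CC=O
F6 | step 18 | 2-(trimethylsilyl)ethyl (5S,6S,9S)-6-{(4R,6R)-4,6-dimethyl-7-[(triethylsilyl)oxy]hept-1-en-1-yl}-4-methoxy-9-methyl-2-oxo-1-oxaspiro[4.5]deca-3,7-diene-8-carboxylate (E/Z mixture) | CC[Si](CC)(CC)OC[C@H](C)C[C@H](C)CC=C[C@H]1C=C(C(=O)OCC[Si](C)(C)C)[C@@H](C)C[C@]12OC(=O)C=C2OC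
F7 | step 22 | (2Z,4R,6R)-9-[(5S,6S,9S)-4-methoxy-9-methyl-2-oxo-8-{[2-(trimethylsilyl)ethoxy]carbonyl}-1-oxaspiro[4.5]deca-3,7-dien-6-yl]-2,4,6-trimethylnon-2-enoic acid | C/C(C(=O)O)=C/[C@H](C)C[C@H](C)CCC[C@H]1C=C(C(=O)OCC[Si](C)(C)C)[C@@H](C)C[C@]12OC(=O)C=C2OC
F8 | step 22 | (2Z,4R,6R)-9-[(5S,6S,9S)-4-hydroxy-9-methyl-2-oxo-8-{[2-(trimethylsilyl)ethoxy]carbonyl}-1-oxaspiro[4.5]deca-3,7-dien-6-yl]-2,4,6-trimethylnon-2-enoic acid | C/C(C(=O)O)=C/[C@H](C)C[C@H](C)CCC[C@H]1C=C(C(=O)OCC[Si](C)(C)C)[C@@H](C)C[C@]12OC(=O)C=C2O
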